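**Strategy.** The route rests on seeing ring B without C6 as a 2-methylcyclopentenone: C7 is a carbonyl carbon, C8 (with its methyl) and C8a are the two carbons of a propynyl group, and C4a–C5 is a terminal vinyl group, while C1–C4 of ring A form the tether. A single cobalt-mediated Pauson–Khand reaction of an acyclic dienyne then makes C4a–C8a, C5–C7 and C7–C8, closes ring A and the five-membered ring, and fixes C4a from the preset C1 and C2 centres. The precursor has prop-1-ynyl and silyloxymethyl on C1 and E-butenyl and a Z-1,3-dienyl arm on C2, set by an Ireland–Claisen rearrangement; C6 is inserted later.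

Key step: step 11

Remarks on the chemistry
- Locants: the octalin numbering of the target is used for every intermediate (C1 dienoic chain, C2 butenyl, C3 and C8 methyl, C7 oxygen; ring A = C1–C4, C4a, C8a; ring B = C4a–C8a). In the target H4a, H8a, the C1 chain, the C2 butenyl group, the C8 methyl group and the C7 oxygen all lie on one face, called β here.
- The C1 oxygen is carried as a tert-butyldimethylsilyl (TBS) ether: fluoride removes it, so no oxidant meets the doubly allylic C2–H, and the freed hydroxyl is needed in step 14.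
- H8a must enter on the face that carries the C1 substituent, which stands perpendicular to the enone plane of 19. A reagent from outside would add anti to that group, so the hydride is delivered from silicon tethered to the C1 oxygen (steps 13 and 14).
- The two alkenyl partners of step 2 must have opposite polarity, so the alkenylalane is coupled directly with the iodide.
- Assumption: the target is taken to be isolable as the free hydrogen sulfate by cold acidification of its salt; the sodium salt is the storable form.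

Step 1
Reactants: 1 acrolein
Product: 2 (3Z)-4-iodopenta-1,3-diene
Conditions: EtPPh3I, n-BuLi, THF, 20 °C; I2, −78 °C; NaN(SiMe3)2, −20 °C; then 1, −78 → −20 °C; kept cold and dark
Reagents that add atoms: (1-iodoethylidene)triphenylphosphorane, made in the flask from ethyltriphenylphosphonium iodide, CC(I)=P(c1ccccc1)(c1ccccc1)c1ccccc1
Why: Wittig olefination with the α-iodo ylide (Stork–Zhao type), in which the non-stabilised ylide reacts through the cis-oxaphosphetane and so places iodine cis to the vinyl group (Z), carbonyl addition being faster than conjugate addition at −78 °C.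

Step 2
Reactants: 3 (2R)-but-3-yn-2-ol; 2 (3Z)-4-iodopenta-1,3-diene
Product: 5 (2R,3E,5Z)-3,5-dimethylocta-3,5,7-trien-2-ol, via alkenylalane 4 (not isolated)
Conditions: AlMe3 (3 equiv), (C5H5)2ZrCl2 (0.25 equiv), CH2Cl2, 0 → 20 °C; then 2, ZnCl2, Pd(PPh3)4 (5 mol %), THF, 20 °C, dark; aq. KNaC4H4O6 at 0 °C
Reagents that add atoms: trimethylaluminium C[Al](C)C
Why: Zirconium-catalysed carboalumination adds methyl and aluminium syn across the alkyne (methyl to the internal carbon, E-alkenylalane) without touching the carbinol centre, and the zinc-assisted palladium-catalysed alkenyl–alkenyl coupling (Negishi type) joins it to the Z-iodide with retention at both alkenes; everything is kept at or below 20 °C because the Z-triene can undergo a 1,7-hydrogen shift.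

Step 3
Reactants: 6 propane-1,3-diol
Product: 7 3-[(tert-butyldimethylsilyl)oxy]propan-1-ol
Conditions: NaH (1 equiv), THF, 20 °C; TBSCl (1 equiv)
Reagents that add atoms: tert-butyldimethylsilyl chloride CC(C)(C)[Si](C)(C)Cl
Why: Monosilylation through the sparingly soluble monosodium alkoxide of the diol, which is silylated once.

Step 4
Reactants: 7 3-[(tert-butyldimethylsilyl)oxy]propan-1-ol
Product: 8 3-[(tert-butyldimethylsilyl)oxy]propanoic acid
Conditions: TEMPO (cat.), NaClO2, NaOCl (cat.), MeCN, NaH2PO4/Na2HPO4 buffer (pH 6.7), 35 °C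
Reagents that add atoms: sodium chlorite [Na+].[O-]Cl=O
Why: Nitroxyl-catalysed oxidation of the primary alcohol to the aldehyde and chlorite oxidation to the acid at near-neutral pH, under which a primary silyl ether survives.

Step 5
Reactants: 5 (2R,3E,5Z)-3,5-dimethylocta-3,5,7-trien-2-ol; 8 3-[(tert-butyldimethylsilyl)oxy]propanoic acid
Product: 9 (2R,3E,5Z)-3,5-dimethylocta-3,5,7-trien-2-yl 3-[(tert-butyldimethylsilyl)oxy]propanoate
Conditions: N,N'-dicyclohexylcarbodiimide, DMAP (cat.), CH2Cl2, 0 °C, dark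
Reagents that add atoms: none
Why: Carbodiimide esterification (Steglich) transfers the acyl group to oxygen, so the carbinol stereocentre is untouched and the cold neutral medium spares the triene.

Step 6
Reactants: 9 (2R,3E,5Z)-3,5-dimethylocta-3,5,7-trien-2-yl 3-[(tert-butyldimethylsilyl)oxy]propanoate
Product: 12 (2S,3R,4E)-2-{[(tert-butyldimethylsilyl)oxy]methyl}-4-methyl-3-[(2Z)-penta-2,4-dien-2-yl]hex-4-enoic acid, via silyl ketene acetal 10 (not isolated), via silyl ester 11 (not isolated)
Conditions: LiN(i-Pr)2, THF–DMPU (3:1), −78 °C, 3 min; TBSCl, −78 → 20 °C; aq. K2CO3, MeOH; citric acid to pH 4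
Reagents that add atoms: none
Why: Ireland–Claisen rearrangement in which the polar cosolvent gives the Z(O) ketene acetal (CH2OTBS cis to OSi) and a chair with the carbinol methyl equatorial transfers the (R) centre to C2, while the E alkene plus Z(O) geometry places CH2OTBS and the butenyl group in the relationship that becomes cis on ring A, and the new butenyl alkene is E; fast silyl trapping at −78 °C limits β-elimination of the silyloxy group.

Step 7
Reactants: 12 (2S,3R,4E)-2-{[(tert-butyldimethylsilyl)oxy]methyl}-4-methyl-3-[(2Z)-penta-2,4-dien-2-yl]hex-4-enoic acid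
Product: 13 (2R,3R,4E)-2-{[(tert-butyldimethylsilyl)oxy]methyl}-4-methyl-3-[(2Z)-penta-2,4-dien-2-yl]hex-4-en-1-ol
Conditions: LiAlH4, Et2O, 0 °C
Reagents that add atoms: none
Why: Hydride reduction of the carboxylate to the primary alcohol, to which the alkenes, the diene and the silyl ether are inert and which touches no stereocentre.

Step 8
Reactants: 13 (2R,3R,4E)-2-{[(tert-butyldimethylsilyl)oxy]methyl}-4-methyl-3-[(2Z)-penta-2,4-dien-2-yl]hex-4-en-1-ol
Product: 14 (2S,3R,4E)-2-{[(tert-butyldimethylsilyl)oxy]methyl}-4-methyl-3-[(2Z)-penta-2,4-dien-2-yl]hex-4-enal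
Conditions: Dess–Martin periodinane, CH2Cl2, 0 → 20 °C; used at once
Reagents that add atoms: none
Why: Dess–Martin oxidation is non-basic, so the α-stereocentre C1 with its β-silyloxy group neither epimerises nor eliminates.

Step 9
Reactants: 14 (2S,3R,4E)-2-{[(tert-butyldimethylsilyl)oxy]methyl}-4-methyl-3-[(2Z)-penta-2,4-dien-2-yl]hex-4-enal
Product: 15 1,1-dibromoalkene of 14 (CH=CBr2 in place of CHO; C1 and C2 unchanged)
Conditions: CBr4, PPh3, Zn, CH2Cl2, 20 °C; then 14, 0 °C
Reagents that add atoms: carbon tetrabromide BrC(Br)(Br)Br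
Why: Corey–Fuchs dibromo-olefination, in which the dibromomethylene ylide formed with zinc reacts with the aldehyde in a Wittig sense without added base.

Step 10
Reactants: 15 1,1-dibromoalkene of 14
Product: 17 tert-butyl{[(2R,3R,4E)-4-methyl-3-[(2Z)-penta-2,4-dien-2-yl]-2-(prop-1-yn-1-yl)hex-4-en-1-yl]oxy}dimethylsilane, via lithium acetylide 16 (not isolated)
Conditions: n-BuLi (2.1 equiv), THF, −78 °C; MeI, −78 → 0 °C
Reagents that add atoms: iodomethane CI
Why: Second stage of the Corey–Fuchs sequence, bromine–lithium exchange and 1,2-shift (Fritsch–Buttenberg–Wiechell) giving the lithium acetylide that iodomethane methylates on carbon; exchange at −78 °C outruns addition of butyllithium to the diene.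

Step 11
Reactants: 17 tert-butyl{[(2R,3R,4E)-4-methyl-3-[(2Z)-penta-2,4-dien-2-yl]-2-(prop-1-yn-1-yl)hex-4-en-1-yl]oxy}dimethylsilane
Product: 19 (4R,5R,7aR)-5-[(2E)-but-2-en-2-yl]-4-{[(tert-butyldimethylsilyl)oxy]methyl}-3,6-dimethyl-1,4,5,7a-tetrahydro-2H-inden-2-one, via alkyne hexacarbonyldicobalt complex 18 (not isolated)
Conditions: Co2(CO)8 (1.1 equiv), CH2Cl2, 20 °C; N-methylmorpholine N-oxide (8 equiv), 0 → 20 °C
Reagents that add atoms: dicobalt octacarbonyl (source of the C7 carbonyl) O=C=[Co](=C=O)(=C=O)(=C=O)[Co](=C=O)(=C=O)(=C=O)=C=O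
Why: Co2(CO)8 binds the propynyl group as its hexacarbonyldicobalt complex; loss of CO (N-oxide) lets the terminal vinyl group coordinate and insert into the Co–C8a bond (C4a–C8a), and CO insertion followed by reductive elimination forms C5–C7 and C7–C8. The closest known reaction type is the intramolecular Pauson–Khand reaction of 1,7-enynes whose tether holds a cis alkene or an arene, which gives hexahydroindenones. Ring A (six-membered) closes in the exo mode by alkene insertion, C5 staying outside the ring, and the five-membered enone closes by carbonylative reductive elimination from the cobaltacycle, a formal [2+2+1] addition. The one new stereocentre, C4a, is controlled by C1: allylic 1,3-strain between the alkyne methyl group (later C8–CH3) and C1 puts H1 in the enone plane and CH2OTBS perpendicular to it, ring A must then fold to the other face, and H4a ends cis to CH2OTBS with the C2 butenyl group pseudo-equatorial. The step needs chemoselectivity for the monosubstituted C4a=C5 alkene and a temperature low enough to avoid a 1,5-hydrogen shift of the Z-diene; the trisubstituted alkenes do not insert, the Z-diene cannot reach the alkyne in a [4+2] sense, and N-oxide promotion allows 0–20 °C.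

Step 12
Reactants: 19 (4R,5R,7aR)-5-[(2E)-but-2-en-2-yl]-4-{[(tert-butyldimethylsilyl)oxy]methyl}-3,6-dimethyl-1,4,5,7a-tetrahydro-2H-inden-2-one
Product: 20 (4R,5R,7aR)-5-[(2E)-but-2-en-2-yl]-4-(hydroxymethyl)-3,6-dimethyl-1,4,5,7a-tetrahydro-2H-inden-2-one
Conditions: HF·pyridine, pyridine, THF, 0 → 20 °C
Reagents that add atoms: none
Why: Fluoride cleaves the Si–O bond of the primary silyl ether in a weakly acidic medium that avoids γ-deprotonation of the enone at C1 or C4a.

Step 13
Reactants: 20 (4R,5R,7aR)-5-[(2E)-but-2-en-2-yl]-4-(hydroxymethyl)-3,6-dimethyl-1,4,5,7a-tetrahydro-2H-inden-2-one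
Product: 21 diisopropylsilyl ether of 20 (C1–CH2–O–SiH(i-Pr)2)
Conditions: (i-Pr)2SiHCl, imidazole, CH2Cl2, 0 °C
Reagents that add atoms: chlorodiisopropylsilane CC(C)[SiH](Cl)C(C)C
Why: Silylation of the primary alcohol with the hindered chlorosilane places an Si–H bond five atoms from C8a on the β face.

Step 14
Reactants: 21 diisopropylsilyl ether of 20
Product: 23 (3R,3aR,4S,5R,7aS)-5-[(2E)-but-2-en-2-yl]-4-(hydroxymethyl)-3,6-dimethyl-1,3,3a,4,5,7a-hexahydro-2H-inden-2-one, via enol ether silyl triflate 22 (not isolated)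
Conditions: Me3SiOTf (1.1 equiv), 2,6-di-tert-butylpyridine (0.2 equiv), CH2Cl2, −78 → −20 °C; HF·pyridine, pyridine, THF, 0 → 20 °C; K2CO3 (cat.), MeOH, 20 °C
Reagents that add atoms: none
Why: Proposed new method: Me3SiOTf O-silylates the enone to a 2-silyloxyallyl cation whose electrophilic terminus C8a lies directly beneath the perpendicular C1–CH2–O–SiH(i-Pr)2 arm, so hydride passes from silicon to C8a through a six-membered chair-like array on the β face (H8a cis to H4a and to the C1 substituent), the silicon leaving as its triflate and the ketone as enol ether 22, after which fluoride frees alcohol and ketone and carbonate equilibrates the C8 methyl group to the β position trans to the C8a–C1 bond; the closest known reaction types are the Lewis acid-promoted intramolecular hydrosilylation of β-silyloxy ketones (the same six-membered hydride delivery, there to C=O) and the Lewis acid-mediated conjugate reduction of enones by trialkylsilanes, and delivery from the tether is chosen because an external hydride would add anti to the C1 substituent.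

Step 15
Reactants: 23 (3R,3aR,4S,5R,7aS)-5-[(2E)-but-2-en-2-yl]-4-(hydroxymethyl)-3,6-dimethyl-1,3,3a,4,5,7a-hexahydro-2H-inden-2-one
Product: 25 (1R,4aS,7R,8S,8aR)-7-[(2E)-but-2-en-2-yl]-8-(hydroxymethyl)-1,6-dimethyl-3,4,4a,7,8,8a-hexahydronaphthalen-2(1H)-one, via 6-trimethylsilyl ketone 24 (not isolated)
Conditions: AlMe3 (2.5 equiv), Me3SiCHN2 (1.5 equiv), CH2Cl2, −78 → −20 °C; 1 M HCl, THF, 0 °C, brief
Reagents that add atoms: trimethylsilyldiazomethane C[Si](C)(C)C=[N+]=[N-]
Why: Lewis acid-promoted diazoalkane homologation (Tiffeneau–Demjanov type) in which the alcohol is first masked as its aluminium alkoxide, the diazo carbon adds to C7 and the less substituted C5 migrates in preference to the methyl-bearing C8, the silyl group blocks a second insertion and is lost on protonation, and the cold non-equilibrating work-up leaves C8 and the ring fusion as set.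

Step 16
Reactants: 25 (1R,4aS,7R,8S,8aR)-7-[(2E)-but-2-en-2-yl]-8-(hydroxymethyl)-1,6-dimethyl-3,4,4a,7,8,8a-hexahydronaphthalen-2(1H)-one
Product: 26 (1R,2S,4aS,7R,8S,8aR)-7-[(2E)-but-2-en-2-yl]-8-(hydroxymethyl)-1,6-dimethyl-1,2,3,4,4a,7,8,8a-octahydronaphthalen-2-ol
Conditions: LiBH(s-Bu)3 (2.5 equiv), THF, −78 °C; aq. NH4Cl
Reagents that add atoms: none
Why: The bulky trialkylborohydride attacks the cyclohexanone from the equatorial direction, avoiding the axial hydrogens on C5 and C8a, and gives the axial 7β-alcohol cis to the equatorial C8 methyl group, the isolated alkenes being inert.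

Step 17
Reactants: 26 (1R,2S,4aS,7R,8S,8aR)-7-[(2E)-but-2-en-2-yl]-8-(hydroxymethyl)-1,6-dimethyl-1,2,3,4,4a,7,8,8a-octahydronaphthalen-2-ol
Product: 27 7β-hydroxy aldehyde (CHO on C1; all ring centres as in the target)
Conditions: TEMPO (0.1 equiv), PhI(OAc)2 (1.2 equiv), CH2Cl2, 20 °C
Reagents that add atoms: none
Why: Nitroxyl-catalysed oxidation with the hypervalent iodine co-oxidant is selective for the primary alcohol over the hindered axial secondary one and is non-basic, so C1 is not epimerised; the two groups cannot form a lactol because they are trans-disposed on ring B.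

Step 18
Reactants: 27 7β-hydroxy aldehyde; 28 triethyl (2E)-4-phosphonobut-2-enoate
Product: 29 ethyl (2E,4E)-5-[(1S,2R,4aS,7S,8R,8aR)-2-[(2E)-but-2-en-2-yl]-7-hydroxy-3,8-dimethyl-1,2,4a,5,6,7,8,8a-octahydronaphthalen-1-yl]penta-2,4-dienoate
Conditions: 28 (2.5 equiv), LiN(SiMe3)2 (2.4 equiv), THF, −78 °C; then 27, −78 → 0 °C
Reagents that add atoms: none
Why: Horner–Wadsworth–Emmons reaction of the vinylogous phosphonate anion forms the new alkene E beside the existing E alkene, the lithium alkoxide of the C7 hydroxyl being a spectator and the low temperature protecting C1.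

Step 19
Reactants: 29 ethyl (2E,4E)-5-[(1S,2R,4aS,7S,8R,8aR)-2-[(2E)-but-2-en-2-yl]-7-hydroxy-3,8-dimethyl-1,2,4a,5,6,7,8,8a-octahydronaphthalen-1-yl]penta-2,4-dienoate
Product: 30 sodium salt of the 7-O-sulfate of 29
Conditions: SO3·pyridine (5 equiv), pyridine, 45 °C; aq. NaHCO3
Reagents that add atoms: sulfur trioxide–pyridine O=S(=O)([O-])[n+]1ccccc1; sodium hydrogencarbonate [Na+].OC([O-])=O
Why: O-Sulfation of the secondary alcohol by the sulfur trioxide–amine complex with retention at C7 (the C–O bond is not broken), to which the dienoate and the alkenes are inert.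

Step 20
Reactants: 30 sodium salt of the 7-O-sulfate of 29
Product: 31 target, (2E,4E)-5-[(1S,2R,4aS,7S,8R,8aR)-2-[(2E)-but-2-en-2-yl]-3,8-dimethyl-7-(sulfooxy)-1,2,4a,5,6,7,8,8a-octahydronaphthalen-1-yl]penta-2,4-dienoic acid
Conditions: LiOH, THF–MeOH–H2O, 20 °C; 1 M HCl to pH 2, 0 °C; immediate extraction (n-BuOH) and freeze-drying
Reagents that add atoms: lithium hydroxide [Li+].[OH-]
Why: Saponification of the ethyl ester, to which alkyl sulfate monoesters are inert, followed by cold acidification gives the carboxylic acid and the hydrogen sulfate.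

Compound list
1 | acrolein | C=CC=O | starting material
2 | (3Z)-4-iodopenta-1,3-diene | C=C/C=C(I)/C | intermediate
3 | (2R)-but-3-yn-2-ol | C[C@@H](O)C#C | starting material
4 | (E)-alkenyldimethylalane, aluminium alkoxide of (2R)-3-methylbut-3-en-2-ol metalated at C4 | C[C@@H](O[Al](C)C)/C(C)=C/[Al](C)C | intermediate
5 | (2R,3E,5Z)-3,5-dimethylocta-3,5,7-trien-2-ol | C[C@@H](O)/C(C)=C/C(C)=C\C=C | intermediate
6 | propane-1,3-diol | OCCCO | starting material
7 | 3-[(tert-butyldimethylsilyl)oxy]propan-1-ol | CC(C)(C)[Si](C)(C)OCCCO | intermediate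
8 | 3-[(tert-butyldimethylsilyl)oxy]propanoic acid | CC(C)(C)[Si](C)(C)OCCC(=O)O | intermediate
9 | (2R,3E,5Z)-3,5-dimethylocta-3,5,7-trien-2-yl 3-[(tert-butyldimethylsilyl)oxy]propanoate | C[C@@H](OC(=O)CCO[Si](C)(C)C(C)(C)C)/C(C)=C/C(C)=C\C=C | intermediate
10 | Z(O) tert-butyldimethylsilyl ketene acetal of 9 (CH2OTBS cis to OSi) | C[C@@H](O/C(O[Si](C)(C)C(C)(C)C)=C/CO[Si](C)(C)C(C)(C)C)/C(C)=C/C(C)=C\C=C | intermediate
11 | tert-butyldimethylsilyl ester of 12 | C/C=C(\C)[C@H](/C(C)=C\C=C)[C@H](C(=O)O[Si](C)(C)C(C)(C)C)CO[Si](C)(C)C(C)(C)C | intermediate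
12 | (2S,3R,4E)-2-{[(tert-butyldimethylsilyl)oxy]methyl}-4-methyl-3-[(2Z)-penta-2,4-dien-2-yl]hex-4-enoic acid | C/C=C(\C)[C@H](/C(C)=C\C=C)[C@H](C(=O)O)CO[Si](C)(C)C(C)(C)C | intermediate
13 | (2R,3R,4E)-2-{[(tert-butyldimethylsilyl)oxy]methyl}-4-methyl-3-[(2Z)-penta-2,4-dien-2-yl]hex-4-en-1-ol | C/C=C(\C)[C@H](/C(C)=C\C=C)[C@H](CO)CO[Si](C)(C)C(C)(C)C | intermediate
14 | (2S,3R,4E)-2-{[(tert-butyldimethylsilyl)oxy]methyl}-4-methyl-3-[(2Z)-penta-2,4-dien-2-yl]hex-4-enal | C/C=C(\C)[C@H](/C(C)=C\C=C)[C@H](C=O)CO[Si](C)(C)C(C)(C)C | intermediate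
15 | 1,1-dibromoalkene of 14 (CH=CBr2 on C1) | C/C=C(\C)[C@H](/C(C)=C\C=C)[C@H](C=C(Br)Br)CO[Si](C)(C)C(C)(C)C | intermediate
16 | lithium acetylide (C1–C≡C–Li) | C/C=C(\C)[C@H](/C(C)=C\C=C)[C@H](C#C[Li])CO[Si](C)(C)C(C)(C)C | intermediate
17 | Pauson–Khand precursor, tert-butyl{[(2R,3R,4E)-4-methyl-3-[(2Z)-penta-2,4-dien-2-yl]-2-(prop-1-yn-1-yl)hex-4-en-1-yl]oxy}dimethylsilane | C/C=C(\C)[C@H](/C(C)=C\C=C)[C@H](C#CC)CO[Si](C)(C)C(C)(C)C | intermediate
18 | hexacarbonyldicobalt complex of the propynyl group of 17 | C/C=C(\C)[C@H](/C(C)=C\C=C)[C@@H](CO[Si](C)(C)C(C)(C)C)C12[Co]3(=C=O)(=C=O)(=C=O)[Co]1(=C=O)(=C=O)(=C=O)C23C | intermediate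
19 | bicyclo[4.3.0] dienone (ring A plus ring B without C6; 1β-CH2OTBS, 2β-butenyl, 4aβ-H), (4R,5R,7aR)-5-[(2E)-but-2-en-2-yl]-4-{[(tert-butyldimethylsilyl)oxy]methyl}-3,6-dimethyl-1,4,5,7a-tetrahydro-2H-inden-2-one | C/C=C(\C)[C@@H]1C(C)=C[C@H]2CC(=O)C(C)=C2[C@@H]1CO[Si](C)(C)C(C)(C)C | intermediate
20 | (4R,5R,7aR)-5-[(2E)-but-2-en-2-yl]-4-(hydroxymethyl)-3,6-dimethyl-1,4,5,7a-tetrahydro-2H-inden-2-one | C/C=C(\C)[C@@H]1C(C)=C[C@H]2CC(=O)C(C)=C2[C@@H]1CO | intermediate
21 | diisopropylsilyl ether of 20 | C/C=C(\C)[C@@H]1C(C)=C[C@H]2CC(=O)C(C)=C2[C@@H]1CO[SiH](C(C)C)C(C)C | intermediate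
22 | C7 trimethylsilyl enol ether with 8aβ-H and C1–CH2–O–Si(i-Pr)2–OTf | C/C=C(\C)[C@@H]1C(C)=C[C@H]2CC(O[Si](C)(C)C)=C(C)[C@H]2[C@@H]1CO[Si](OS(=O)(=O)C(F)(F)F)(C(C)C)C(C)C | intermediate
23 | cis-hydrindanone (1β-CH2OH, 2β-butenyl, 4aβ-H, 8aβ-H, 8β-CH3), (3R,3aR,4S,5R,7aS)-5-[(2E)-but-2-en-2-yl]-4-(hydroxymethyl)-3,6-dimethyl-1,3,3a,4,5,7a-hexahydro-2H-inden-2-one | C/C=C(\C)[C@@H]1C(C)=C[C@H]2CC(=O)[C@H](C)[C@H]2[C@@H]1CO | intermediate
24 | 6-trimethylsilyl derivative of 25 (C6 configuration undefined) | C/C=C(\C)[C@@H]1C(C)=C[C@H]2CC([Si](C)(C)C)C(=O)[C@H](C)[C@H]2[C@@H]1CO | intermediate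
25 | cis-decalone, (1R,4aS,7R,8S,8aR)-7-[(2E)-but-2-en-2-yl]-8-(hydroxymethyl)-1,6-dimethyl-3,4,4a,7,8,8a-hexahydronaphthalen-2(1H)-one | C/C=C(\C)[C@@H]1C(C)=C[C@H]2CCC(=O)[C@H](C)[C@H]2[C@@H]1CO | intermediate
26 | (1R,2S,4aS,7R,8S,8aR)-7-[(2E)-but-2-en-2-yl]-8-(hydroxymethyl)-1,6-dimethyl-1,2,3,4,4a,7,8,8a-octahydronaphthalen-2-ol | C/C=C(\C)[C@@H]1C(C)=C[C@H]2CC[C@H](O)[C@H](C)[C@H]2[C@@H]1CO | intermediate
27 | 7β-hydroxy aldehyde, 2-[(2E)-but-2-en-2-yl]-7-hydroxy-3,8-dimethyl-1,2,4a,5,6,7,8,8a-octahydronaphthalene-1-carbaldehyde with all ring centres as in the target | C/C=C(\C)[C@@H]1C(C)=C[C@H]2CC[C@H](O)[C@H](C)[C@H]2[C@@H]1C=O | intermediate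
28 | triethyl (2E)-4-phosphonobut-2-enoate | CCOC(=O)/C=C/CP(=O)(OCC)OCC | starting material
29 | ethyl (2E,4E)-5-[(1S,2R,4aS,7S,8R,8aR)-2-[(2E)-but-2-en-2-yl]-7-hydroxy-3,8-dimethyl-1,2,4a,5,6,7,8,8a-octahydronaphthalen-1-yl]penta-2,4-dienoate | C/C=C(\C)[C@@H]1C(C)=C[C@H]2CC[C@H](O)[C@H](C)[C@H]2[C@@H]1/C=C/C=C/C(=O)OCC | intermediate
30 | sodium salt of the 7-O-sulfate of 29 | C/C=C(\C)[C@@H]1C(C)=C[C@H]2CC[C@H](OS(=O)(=O)[O-])[C@H](C)[C@H]2[C@@H]1/C=C/C=C/C(=O)OCC.[Na+] | intermediate
31 | (2E,4E)-5-[(1S,2R,4aS,7S,8R,8aR)-2-[(2E)-but-2-en-2-yl]-3,8-dimethyl-7-(sulfooxy)-1,2,4a,5,6,7,8,8a-octahydronaphthalen-1-yl]penta-2,4-dienoic acid | C/C=C(\C)[C@@H]1C(C)=C[C@H]2CC[C@H](OS(=O)(=O)O)[C@H](C)[C@H]2[C@@H]1/C=C/C=C/C(=O)O | target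

Total step count: 20. Longest linear sequence: 18 steps (steps 1, 2 and 5–20 from acrolein; the same length from propane-1,3-diol through steps 3, 4 and 5–20).

Steps most likely to fail

Step 14 (proposed new method). The hydride transfer may stall at the hindered, fully substituted C8a; the silyl triflate may exchange at the Si–O bond before transfer; or the activated enone may be attacked by the butenyl alkene. The fallback uses known chemistry and runs from 20 back to 23. Hydroxyl-directed hydrogenation with [Ir(cod)(PCy3)(py)]PF6 (5 mol %) under H2 (1 atm) in CH2Cl2 at 0 °C, in which iridium bound to the C1 hydroxymethyl group adds both hydrogens to C8=C8a from the β face, gives the 8-epi hydroxy ketone F1 (H8 and H8a β, methyl α). K2CO3 in MeOH then inverts C8 and gives 23. The run is stopped at partial conversion, because this catalyst also saturates the two trisubstituted alkenes, and recovered 20 is recycled.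

Step 11 (key step). Formation of the cobaltacycle may be slow for a 1,7-enyne, cobalt may be held by the diene, and forcing the reaction by heat would start the 1,5-hydrogen shift of the Z-diene. The fallback runs from 17 back to 19. Oxidative bicyclisation with zirconocene, made from (C5H5)2ZrCl2 and n-BuLi (2 equiv) in THF at −78 to 20 °C, gives the zirconabicycle F2 (Zr bonded to C5 and C8), with the same allylic 1,3-strain control of C4a. CO (1 atm, 0 °C) then inserts and protonolysis with cold aq. HCl releases 19.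

Step 2. Carbometalation of the aluminium alkoxide may be slow or incomplete, the excess alane may transfer methyl to 2, and the triene may isomerise by 1,7-hydrogen shift during a long one-pot run. The fallback runs from 3 (with 2) back to 5. The alane 4 is quenched with iodine (THF, −30 °C) and (2R,3E)-4-iodo-3-methylbut-3-en-2-ol F3 is isolated. Separately, 2 is converted by t-BuLi (2 equiv, Et2O, −78 °C) and ZnCl2 into (Z)-penta-1,3-dien-4-ylzinc chloride F4. F3 (as its sodium alkoxide, NaH) and F4 are coupled with Pd(PPh3)4 (5 mol %) in THF at 0–20 °C to give 5.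

Further compounds
F1 | step 14 | 8-epi hydroxy ketone (8α-methyl epimer of 23) | C/C=C(\C)[C@@H]1C(C)=C[C@H]2CC(=O)[C@@H](C)[C@H]2[C@@H]1CO
F2 | step 11 | zirconabicycle from 17 (bis(cyclopentadienyl)zirconium bonded to C5 and C8) | C/C=C(\C)[C@@H]1C(C)=C[C@H]2C[Zr](C3C=CC=C3)(C3C=CC=C3)C(C)=C2[C@@H]1CO[Si](C)(C)C(C)(C)C
F3 | step 2 | (2R,3E)-4-iodo-3-methylbut-3-en-2-ol | C[C@@H](O)/C(C)=C/I
F4 | step 2 | (Z)-penta-1,3-dien-4-ylzinc chloride | C=C/C=C([Zn]Cl)/C
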